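**Retrosynthetic overview**
1. Target 27 ← triacetate 26 by lipase hydrolysis of the primary C14 acetate only; 26 ← triol 25 (C1 isovalerate already in place).
2. Ring A oxygens: C2–OH by Luche reduction of the Δ3-en-2-one; C1–O by α′-hydroxylation of that enone. Ring B: C9–OH by C14–OH-directed reduction; C7 isopropenyl by axial cuprate addition to a Δ7-en-9-one.
3. Ring A enone ← allylic oxidation of a Δ3-alkene ← Li/NH3 reduction and enol triflate of a Wieland–Miescher-type enone (sets the trans ring fusion).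
4. C14 ← angular allyl group (isomerisation, oxidative cleavage, reduction); C10 ← organocatalytic desymmetrising aldol of an achiral triketone.
5. Ring order: ring B is present from the start (cyclohexane-1,3-dione); ring A is closed second by Michael addition and aldol condensation (steps 1–2).

Assumption: 2-allylcyclohexane-1,3-dione is a catalogue compound (otherwise one step from cyclohexane-1,3-dione and an allyl electrophile).
Convention: eudesmane numbering (decalin C1–C10; C14 = CH2–O carbon on C10; C15 = CH3 on C4; C11–C13 = isopropenyl on C7); "cis/trans" always means relative to C14.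

**Step 1**
Reactants: 1 2-allylcyclohexane-1,3-dione; 2 ethyl vinyl ketone (pent-1-en-3-one)
Product: 3 2-allyl-2-(3-oxopentyl)cyclohexane-1,3-dione
Conditions: Et3N (0.1 equiv), EtOAc, 40 °C
Reagents that add atoms: none
Why: Base-catalysed Michael addition of the acidic 2-substituted 1,3-dione to the enone gives the achiral, prochiral triketone.

**Step 2**
Reactants: 3 triketone
Product: 4 (S)-8a-allyl-5-methyl-3,4,8,8a-tetrahydronaphthalene-1,6(2H,7H)-dione (10-allyl-4-methyl-Δ4-3,9-dione)
Conditions: N-tosyl-(Ra)-binam-D-prolinamide (5 mol%), PhCO2H (2.5 mol%), neat, 25 → 45 °C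
Reagents that add atoms: none
Why: Hajos–Parrish–Eder–Sauer–Wiechert enamine aldol condensation; the D-proline-derived catalyst differentiates the two enantiotopic ring carbonyls and sets C10 in the sense of (R)-Wieland–Miescher ketone (S by CIP here because allyl outranks the ring CH2).

**Step 3**
Reactants: 4 enedione
Product: 5 C9 ethylene ketal of 4
Conditions: ethylene glycol (5 equiv), TsOH·H2O (cat.), 4 Å MS, CH2Cl2, rt
Reagents that add atoms: ethylene glycol, OCCO
Why: Acid-catalysed ketalisation is selective for the saturated C9 ketone over the conjugated, tetrasubstituted enone carbonyl, as with the Wieland–Miescher ketone.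

**Step 4**
Reactants: 5 allyl ketal
Product: 6 10-[(E)-prop-1-enyl] isomer of 5
Conditions: RuHCl(CO)(PPh3)3 (3 mol%), toluene, 90 °C
Reagents that add atoms: none
Why: Ruthenium-hydride olefin isomerisation (hydrometalation/β-hydride elimination) moves the terminal alkene to the more stable internal (E) position; the enone alkene cannot migrate.

**Step 5**
Reactants: 6 propenyl ketal
Product: 7 angular aldehyde (C14 = CHO) enone ketal
Conditions: OsO4 (2 mol%), NaIO4 (4 equiv), 2,6-lutidine, dioxane/H2O 3:1, rt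
Reagents that add atoms: osmium tetroxide (catalytic, re-oxidised by periodate), O=[Os](=O)(=O)=O; sodium periodate, [Na+].[O-]I(=O)(=O)=O
Why: Lemieux–Johnson cleavage; OsO4 dihydroxylates the electron-rich disubstituted alkene and leaves the electron-poor tetrasubstituted enone alone, and periodate cleaves the diol.

**Step 6**
Reactants: 7 aldehyde
Product: 8 C14 primary alcohol (enone ketal)
Conditions: NaBH4 (0.4 equiv), EtOH/CH2Cl2, −78 °C
Reagents that add atoms: none
Why: Chemoselective borohydride reduction; at −78 °C the aldehyde reacts far faster than the conjugated ketone.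

**Step 7**
Reactants: 8 alcohol
Product: 9 C14 triisopropylsilyl ether
Conditions: i-Pr3SiOTf, 2,6-lutidine, CH2Cl2, 0 °C
Reagents that add atoms: triisopropylsilyl triflate, CC(C)[Si](OS(=O)(=O)C(F)(F)F)(C(C)C)C(C)C
Why: O-silylation; TIPS is aprotic (no internal proton delivery in step 8) and survives Li/NH3 and the aqueous acid of step 11.

**Step 8**
Reactants: 9 enone
Product: 11 C3 enol triflate of the trans-decalin (Δ3), via lithium Δ3-enolate 10 (not isolated)
Conditions: Li (2.5 equiv), t-BuOH (1 equiv), NH3/THF, −78 °C; isoprene; remove NH3; PhNTf2, THF, −78 → 0 °C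
Reagents that add atoms: N-phenylbis(trifluoromethanesulfonimide), O=S(=O)(N(c1ccccc1)S(=O)(=O)C(F)(F)F)C(F)(F)F
Why: Dissolving-metal (Birch-type) enone reduction protonates C5 axially, anti to the angular CH2OTIPS, giving H5 trans to C14 (trans-decalin); the regiospecific enolate is O-triflated.

**Step 9**
Reactants: 11 enol triflate
Product: 12 Δ3-alkene (C3=C4 with 4-methyl; C9 ketal; C14–OTIPS)
Conditions: Pd(OAc)2 (5 mol%), PPh3 (10 mol%), HCO2H, n-Bu3N, DMF, 60 °C
Reagents that add atoms: none
Why: Palladium-catalysed formate reduction of a vinyl triflate (oxidative addition of zerovalent palladium, decarboxylation of formate to a hydride, reductive elimination) fixes the alkene at C3=C4.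

**Step 10**
Reactants: 12 alkene
Product: 13 Δ3-en-2-one
Conditions: Rh2(cap)4 (cap = caprolactamate, 1 mol%), t-BuOOH (5 equiv), K2CO3, CH2Cl2, rt
Reagents that add atoms: tert-butyl hydroperoxide, CC(C)(C)OO
Why: Peroxyl-radical allylic oxidation at the only allylic CH2 (C2, next to the CH= terminus), the regiochemistry of the valencene → nootkatone and α-pinene → verbenone oxidations.

**Step 11**
Reactants: 13 enone ketal
Product: 14 Δ3-ene-2,9-dione
Conditions: 2 M HCl, THF, rt
Reagents that add atoms: water, O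
Why: Acid hydrolysis of the dioxolane; the primary TIPS ether and the enone are stable to these conditions.

**Step 12**
Reactants: 14 dione
Product: 15 Δ3,7-diene-2,9-dione
Conditions: IBX (2.5 equiv), DMSO, 70 °C
Reagents that add atoms: none
Why: IBX α,β-dehydrogenation acts only on the C9 ketone (C8–C7), because the α′ carbon of the ring A enone (C1) is flanked by quaternary C10 and cannot be desaturated.

**Step 13**
Reactants: 15 bis-enone
Product: 17 7-isopropenyl-Δ3-ene-2,9-dione (isopropenyl axial and trans to C14), via trimethylsilyl enol ether 16 (not isolated)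
Conditions: CH2=C(CH3)MgBr (1.4 equiv, slow addition), CuBr·SMe2 (20 mol%), Me3SiCl (2 equiv), THF, −78 °C; then 1 M HCl work-up
Reagents that add atoms: isopropenylmagnesium bromide, C=C(C)[Mg]Br
Why: Copper-catalysed conjugate addition goes to the β-monosubstituted ring B enone and not the β,β-disubstituted ring A enone (as with Δ1 of steroidal 1,4-dien-3-ones); stereoelectronic axial attack on the face of axial H5, anti to C14, sets C7.

**Step 14**
Reactants: 17 silyl ether
Product: 18 C14 alcohol (β-hydroxy ketone)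
Conditions: HF·pyridine, pyridine/THF, 0 °C → rt
Reagents that add atoms: none
Why: Fluoride cleavage of the Si–O bond under mildly acidic conditions, which avoids retro-aldol loss of the angular CH2OH.

**Step 15**
Reactants: 18 β-hydroxy ketone
Product: 19 9,14-diol (9-OH trans to C14)
Conditions: Me4NBH(OAc)3 (5 equiv), MeCN/AcOH 1:1, −20 °C
Reagents that add atoms: none
Why: Evans–Saksena hydroxyl-directed reduction; the C14-bound alkoxyborohydride delivers hydride to the C9 carbonyl face syn to C14, so the new OH is trans to C14, and the enone (not a β-hydroxy ketone) is untouched.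

**Step 16**
Reactants: 19 diol
Product: 20 9,14-bis(triethylsilyl) ether
Conditions: Et3SiOTf (3 equiv), 2,6-lutidine, CH2Cl2, −78 → 0 °C
Reagents that add atoms: triethylsilyl triflate, CC[Si](CC)(CC)OS(=O)(=O)C(F)(F)F
Why: Silylation masks both hydroxyls for the enolate chemistry and places a bulky axial group at C9 that screens one face of C1.

**Step 17**
Reactants: 20 enone
Product: 22 1-hydroxy-Δ3-en-2-one (1-OH cis to C14), via lithium dienolate 21 (not isolated)
Conditions: LiN(i-Pr)2 (1.2 equiv), THF, −78 °C; 2-(phenylsulfonyl)-3-phenyloxaziridine, −78 °C; aq. NH4Cl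
Reagents that add atoms: 2-(phenylsulfonyl)-3-phenyloxaziridine, O=S(=O)(c1ccccc1)N1OC1c1ccccc1
Why: Kinetic α′-deprotonation and Davis enolate oxidation; the face of C1 trans to C14 is blocked by the syn-axial C9–OSiEt3, so oxygen arrives cis to C14, which is also the thermodynamically preferred (equatorial) epimer.

**Step 18**
Reactants: 22 ketol
Product: 23 1-O-(3-methylbutanoyl) ester
Conditions: 3-methylbutanoyl chloride, pyridine, DMAP (cat.), CH2Cl2, 0 °C → rt
Reagents that add atoms: 3-methylbutanoyl chloride, CC(C)CC(=O)Cl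
Why: DMAP-catalysed acylation of the only free hydroxyl installs the isovalerate before C2 is unveiled.

**Step 19**
Reactants: 23 acyloxy enone
Product: 24 allylic alcohol (2-OH cis to C14 and to the C1 ester)
Conditions: NaBH4, CeCl3·7H2O, MeOH, −78 °C; AcOH quench
Reagents that add atoms: none
Why: Luche 1,2-reduction; the face of C2 cis to C14 is blocked by the 1,3-diaxial C14H2OSiEt3, so hydride enters trans to C14 and the OH ends cis (as in the axial 2β-ols from steroidal 2-ketones).

**Step 20**
Reactants: 24 bis-silyl ether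
Product: 25 2,9,14-triol 1-isovalerate
Conditions: HF·pyridine, pyridine/THF, 0 °C
Reagents that add atoms: none
Why: Fluoride desilylation under mildly acidic conditions that do not promote acyl migration.

**Step 21**
Reactants: 25 triol
Product: 26 2,9,14-triacetate 1-isovalerate
Conditions: Ac2O, DMAP, pyridine, rt → 40 °C
Reagents that add atoms: acetic anhydride, CC(=O)OC(C)=O
Why: Exhaustive DMAP-catalysed acetylation; acetylation outpaces ester migration.

**Step 22**
Reactants: 26 tetraester
Product: 27 target, (1R,2S,5R,7S,9S,10S)-2,9-diacetoxy-14-hydroxyeudesma-3,11-dien-1-yl 3-methylbutanoate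
Conditions: lipase (immobilised Candida antarctica lipase B), 0.1 M phosphate buffer pH 7.0/acetone 9:1, 30 °C
Reagents that add atoms: none
Why: Enzymatic regioselective ester hydrolysis; the lipase (serine hydrolase) accepts only the unhindered primary acetate and leaves the three secondary esters on the congested decalin, and neutral pH prevents acyl migration.

**Compound list**
1 | 2-allylcyclohexane-1,3-dione | C=CCC1C(=O)CCCC1=O | starting material
2 | ethyl vinyl ketone | CCC(=O)C=C | starting material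
3 | 2-allyl-2-(3-oxopentyl)cyclohexane-1,3-dione | CCC(=O)CCC1(CC=C)C(=O)CCCC1=O | intermediate
4 | (S)-8a-allyl-5-methyl-3,4,8,8a-tetrahydronaphthalene-1,6(2H,7H)-dione | C1CC(=O)[C@@]2(CC=C)C(C1)=C(C)C(=O)CC2 | intermediate
5 | C9 ethylene ketal of 4 | C1CC2(OCCO2)[C@@]3(CC=C)C(C1)=C(C)C(=O)CC3 | intermediate
6 | (E)-propenyl ketal | C1CC2(OCCO2)[C@@]3(/C=C/C)C(C1)=C(C)C(=O)CC3 | intermediate
7 | angular aldehyde | C1CC2(OCCO2)[C@@]3(C=O)C(C1)=C(C)C(=O)CC3 | intermediate
8 | C14 alcohol | C1CC2(OCCO2)[C@@]3(CO)C(C1)=C(C)C(=O)CC3 | intermediate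
9 | C14 TIPS ether | C1CC2(OCCO2)[C@@]3(CO[Si](C(C)C)(C(C)C)C(C)C)C(C1)=C(C)C(=O)CC3 | intermediate
10 | lithium Δ3-enolate, trans-fused (not isolated) | C1CC2(OCCO2)[C@@]3(CO[Si](C(C)C)(C(C)C)C(C)C)[C@H](C1)C(C)=C([O-])CC3.[Li+] | intermediate
11 | C3 enol triflate, trans-decalin | C1CC2(OCCO2)[C@@]3(CO[Si](C(C)C)(C(C)C)C(C)C)[C@H](C1)C(C)=C(OS(=O)(=O)C(F)(F)F)CC3 | intermediate
12 | Δ3-alkene | C1CC2(OCCO2)[C@@]3(CO[Si](C(C)C)(C(C)C)C(C)C)[C@H](C1)C(C)=CCC3 | intermediate
13 | Δ3-en-2-one, C9 ketal | C1CC2(OCCO2)[C@@]3(CO[Si](C(C)C)(C(C)C)C(C)C)[C@H](C1)C(C)=CC(=O)C3 | intermediate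
14 | Δ3-ene-2,9-dione | C1CC(=O)[C@@]2(CO[Si](C(C)C)(C(C)C)C(C)C)[C@H](C1)C(C)=CC(=O)C2 | intermediate
15 | Δ3,7-diene-2,9-dione | C1=CC(=O)[C@@]2(CO[Si](C(C)C)(C(C)C)C(C)C)[C@H](C1)C(C)=CC(=O)C2 | intermediate
16 | C9 trimethylsilyl enol ether (not isolated) | C=C(C)[C@@H]1C=C(O[Si](C)(C)C)[C@@]2(CO[Si](C(C)C)(C(C)C)C(C)C)[C@H](C1)C(C)=CC(=O)C2 | intermediate
17 | 7-isopropenyl-Δ3-ene-2,9-dione, C14–OTIPS | C=C(C)[C@@H]1CC(=O)[C@@]2(CO[Si](C(C)C)(C(C)C)C(C)C)[C@H](C1)C(C)=CC(=O)C2 | intermediate
18 | 14-hydroxy-7-isopropenyl-Δ3-ene-2,9-dione | C=C(C)[C@@H]1CC(=O)[C@@]2(CO)[C@H](C1)C(C)=CC(=O)C2 | intermediate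
19 | 9,14-diol enone (9-OH trans to C14) | C=C(C)[C@@H]1C[C@H](O)[C@@]2(CO)[C@H](C1)C(C)=CC(=O)C2 | intermediate
20 | 9,14-bis(triethylsilyl) ether | C=C(C)[C@@H]1C[C@H](O[Si](CC)(CC)CC)[C@@]2(CO[Si](CC)(CC)CC)[C@H](C1)C(C)=CC(=O)C2 | intermediate
21 | lithium cross-conjugated dienolate (not isolated) | C=C(C)[C@@H]1C[C@H](O[Si](CC)(CC)CC)[C@@]2(CO[Si](CC)(CC)CC)[C@H](C1)C(C)=CC([O-])=C2.[Li+] | intermediate
22 | 1-hydroxy enone (1-OH cis to C14) | C=C(C)[C@@H]1C[C@H](O[Si](CC)(CC)CC)[C@@]2(CO[Si](CC)(CC)CC)[C@H](C1)C(C)=CC(=O)[C@@H]2O | intermediate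
23 | 1-isovalerate enone | C=C(C)[C@@H]1C[C@H](O[Si](CC)(CC)CC)[C@@]2(CO[Si](CC)(CC)CC)[C@H](C1)C(C)=CC(=O)[C@@H]2OC(=O)CC(C)C | intermediate
24 | 2-allylic alcohol (2-OH cis to C14) | C=C(C)[C@@H]1C[C@H](O[Si](CC)(CC)CC)[C@@]2(CO[Si](CC)(CC)CC)[C@H](C1)C(C)=C[C@H](O)[C@@H]2OC(=O)CC(C)C | intermediate
25 | 2,9,14-triol 1-isovalerate | C=C(C)[C@@H]1C[C@H](O)[C@@]2(CO)[C@H](C1)C(C)=C[C@H](O)[C@@H]2OC(=O)CC(C)C | intermediate
26 | 2,9,14-triacetate 1-isovalerate | C=C(C)[C@@H]1C[C@H](OC(C)=O)[C@@]2(COC(C)=O)[C@H](C1)C(C)=C[C@H](OC(C)=O)[C@@H]2OC(=O)CC(C)C | intermediate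
27 | CNP0257109.1 | C=C(C)[C@@H]1C[C@H](OC(C)=O)[C@@]2(CO)[C@H](C1)C(C)=C[C@H](OC(C)=O)[C@@H]2OC(=O)CC(C)C | target

**Totals**
Total steps: 22. Longest linear sequence: 22 steps (fully linear from 1 and 2).

**Three steps most likely to fail, with fallbacks**

Step 10 (allylic oxidation; moderate yield, possible attack at C5 or C15). The fallback replaces C–H oxidation by a 1,2-carbonyl transposition and sets out from 9. Li/NH3 with NH4Cl quench gives the trans-fused saturated 3-ketone F1 (4-methyl equatorial). KN(SiMe3)2 followed by the Davis oxaziridine hydroxylates the kinetic C2 enolate to give the 2-hydroxy-3-ketone F2. Dess–Martin periodinane gives the 2,3-dione, isolated as its diosphenol F3, enolised toward the methyl-bearing C4 as in 3-methylcyclohexane-1,2-dione. Tf2O/pyridine gives the diosphenol triflate F4, and Pd(OAc)2/PPh3 with HCO2H and n-Bu3N removes the triflate. The fallback comes back to the route at 13.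

Step 17 (α′-hydroxylation; face selectivity at a C1 hindered on both sides, and possible γ-deprotonation). The fallback switches from kinetic to thermodynamic control and sets out from 20. If hydroxylation delivers mainly the C1 epimer with 1-OH trans to C14, the 1-epi-ketol F5, it is equilibrated through its enediolate with DBU in toluene at 40 °C under argon. F5 carries its axial OH syn-diaxial to the axial C9–OSiEt3, so the equilibrium lies on the side of the equatorial epimer. The fallback comes back to the route at 22.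

Step 22 (lipase hydrolysis; the neopentyl primary acetate may react slowly, or an ester may migrate once C14–OH is free). The fallback keeps a lipase but uses it for acylation and sets out from 25. Lipase-catalysed transesterification with vinyl chloroacetate in MTBE acylates only the primary hydroxyl to give the 14-O-chloroacetate F6. Ac2O/DMAP/pyridine then gives the 2,9-diacetate 14-chloroacetate F7. Thiourea and NaHCO3 in EtOH remove the chloroacetate chemoselectively in the presence of acetates and isovalerate. The fallback comes back to the route at 27.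

**Further compounds**
F1 | step 10 | trans-fused saturated 3-ketone (4-methyl equatorial, C9 ketal, C14–OTIPS) | C1CC2(OCCO2)[C@@]3(CO[Si](C(C)C)(C(C)C)C(C)C)[C@H](C1)[C@@H](C)C(=O)CC3
F2 | step 10 | 2-hydroxy-3-ketone (2-OH trans to C14) | C1CC2(OCCO2)[C@@]3(CO[Si](C(C)C)(C(C)C)C(C)C)[C@H](C1)[C@@H](C)C(=O)[C@@H](O)C3
F3 | step 10 | diosphenol (3-hydroxy-4-methyl-Δ3-en-2-one) | C1CC2(OCCO2)[C@@]3(CO[Si](C(C)C)(C(C)C)C(C)C)[C@H](C1)C(C)=C(O)C(=O)C3
F4 | step 10 | diosphenol triflate (3-triflyloxy-Δ3-en-2-one) | C1CC2(OCCO2)[C@@]3(CO[Si](C(C)C)(C(C)C)C(C)C)[C@H](C1)C(C)=C(OS(=O)(=O)C(F)(F)F)C(=O)C3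
F5 | step 17 | 1-epi-ketol (1-OH trans to C14) | C=C(C)[C@@H]1C[C@H](O[Si](CC)(CC)CC)[C@@]2(CO[Si](CC)(CC)CC)[C@H](C1)C(C)=CC(=O)[C@H]2O
F6 | step 22 | 14-O-chloroacetate of triol 25 | C=C(C)[C@@H]1C[C@H](O)[C@@]2(COC(=O)CCl)[C@H](C1)C(C)=C[C@H](O)[C@@H]2OC(=O)CC(C)C
F7 | step 22 | 2,9-diacetate 14-chloroacetate 1-isovalerate | C=C(C)[C@@H]1C[C@H](OC(C)=O)[C@@]2(COC(=O)CCl)[C@H](C1)C(C)=C[C@H](OC(C)=O)[C@@H]2OC(=O)CC(C)C
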